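**Strategy.** Ring A is made last. Its C5(OH), C6(H), C7(OMe) and C8(O-butyryl) carbons come from methyl semisquarate, and C4a/C8a are the C5=C6 alkene of a preformed 3-benzyloxy-2-phenyl-4-pyranone (ring C, phenyl in place). The precursor is a 4-butyryloxy-3-methoxycyclobutenone carrying that pyranone at C4; the C8–C8a bond is set by the organolithium addition that makes it. One thermal operation (4π opening, 6π closure, enolisation) forms C4a–C5, builds the benzenoid ring and delivers the para oxygens already differentiated: ketene oxygen as the chelated 5-OH, acylated carbinol oxygen as the 8-butyrate. Hydrogenolysis then frees the 3-OH.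

Key step: step 6

Numbering remark: bicyclic products use flavone numbering (O1, C2 to C8a); monocyclic pyranones keep pyran numbering.

Assumption: in the aqueous methanol of step 2 the hemiacetals 4 and 5 equilibrate with their methyl acetals; they are written as hemiacetals, which does not change the stoichiometry.

**Step 1**
Reactants: 1 furfural; 2 phenylmagnesium bromide
Product: 3 furan-2-yl(phenyl)methanol (racemic)
Conditions: THF, 0 °C to rt; then H2O
Reagents that add atoms: none
Why: Grignard 1,2-addition to the aldehyde; the carbinol center forms racemic, which is immaterial because it becomes sp2 in step 2.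

**Step 2**
Reactants: 3 furan-2-yl(phenyl)methanol
Product: 6 3-hydroxy-2-phenyl-4H-pyran-4-one, via 6-hydroxy-2-phenyl-2H-pyran-3(6H)-one 4 (not isolated), via 4-chloro-6-hydroxy-2-phenyl-2H-pyran-3(6H)-one 5 (not isolated)
Conditions: Cl2 (2.1 equiv), MeOH/H2O, −10 to 0 °C; then MeOH distilled off, 95 °C
Reagents that add atoms: water, O
Why: Achmatowicz rearrangement of the furyl carbinol, α-chlorination of the resulting enone by the second equivalent of halogen, then hot-acid conversion through a 4-chloro-3-hydroxypyrylium ion that water attacks at C4 (the maltol-type one-pot process for 1-(2-furyl)carbinols); the benzylic C2–H should enolise readily and no stereocenter remains.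

**Step 3**
Reactants: 6 3-hydroxy-2-phenyl-4H-pyran-4-one
Product: 7 3-(benzyloxy)-2-phenyl-4H-pyran-4-one
Conditions: BnBr, K2CO3, DMF, 60 °C
Reagents that add atoms: benzyl bromide, BrCc1ccccc1
Why: Williamson O-alkylation of the acidic enolic hydroxyl, as for maltol and kojic acid; the benzyl ether tolerates lithium amide and heat and is removable under neutral conditions.

**Step 4**
Reactants: 8 dimethyl squarate
Product: 10 3-methoxycyclobut-3-ene-1,2-dione (methyl semisquarate), via 4-hydroxy-2,3-dimethoxycyclobut-2-en-1-one 9 (not isolated)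
Conditions: LiAlH(OtBu)3, THF, −78 °C; then conc. aq HCl, CH2Cl2, 0 °C to rt
Reagents that add atoms: water, O
Why: Mono-reduction of one squarate carbonyl by the hindered hydride, then acid ionisation of the carbinol to a methoxy-stabilised allyl cation that water hydrolyses with loss of methanol (1,3-carbonyl transposition, the standard semisquarate preparation).

**Step 5**
Reactants: 7 3-(benzyloxy)-2-phenyl-4H-pyran-4-one; 10 3-methoxycyclobut-3-ene-1,2-dione; 11 butyric anhydride
Product: 14 1-[5-(benzyloxy)-4-oxo-6-phenyl-4H-pyran-2-yl]-2-methoxy-4-oxocyclobut-2-en-1-yl butanoate (racemic), via 6-lithio-3-(benzyloxy)-2-phenyl-4H-pyran-4-one 12 (not isolated), via lithium cyclobutenolate adduct 13 (not isolated)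
Conditions: LiTMP (from TMPH, n-BuLi; 1.1 equiv), THF, −78 °C, 7 added to the base; then 10, −78 °C; then 11 (1.5 equiv), −78 to 0 °C; aq NH4Cl
Reagents that add atoms: none
Why: Deprotonation of the only vinylic C–H next to the ring oxygen (C6, the same mode as C2-lithiation of chromones), 1,2-addition of the organolithium to the ketone-like C2 carbonyl of 10 (flanked by the methoxy carbon; C1 is deactivated as a vinylogous ester), and in-flask O-acylation of the tertiary lithium alkoxide; the quaternary carbinol center forms racemic and is destroyed in step 6.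

**Step 6**
Reactants: 14 1-[5-(benzyloxy)-4-oxo-6-phenyl-4H-pyran-2-yl]-2-methoxy-4-oxocyclobut-2-en-1-yl butanoate
Product: 17 3-(benzyloxy)-8-(butyryloxy)-5-hydroxy-7-methoxyflavone, via (Z)-dienylketene 15 (not isolated), via 4a-H cyclohexadienone tautomer 16 (not isolated)
Conditions: degassed toluene, 110 °C, Ar, 0.02 M
Reagents that add atoms: none
Why: Proposed new method: heating should cleave the C1–C4 bond of the cyclobutenone in a conrotatory 4π opening to the (Z)-dienylketene 15, whose ketene carbon then bonds to pyranone C5 in a 6π electrocyclisation to dienone 16, and enolisation of the C4a–H gives the phenol. The closest known reaction type is the Moore rearrangement of 4-aryl, 4-heteroaryl and 4-alkenyl cyclobutenones bearing hydroxy, silyloxy or alkoxy at C4, which gives hydroquinones still protected on the former carbinol oxygen; the acyloxy group at C4 and a 4-pyranone alkene as the 6π partner are the untested elements. The only ring closed is ring A, a six-membered carbocycle formed by thermal disrotatory electrocyclic closure between the ketene carbon (flavone C5) and pyranone C5 (flavone C4a). No stereocenter survives: the C4a center of 16 is racemic and is erased on aromatisation. The step needs torquoselectivity, which the oxygen on the carbinol carbon should secure by rotating outward as a donor and so turning the pyranonyl group inward beside the ketene; the pattern 8-O-butyryl, 7-OMe, 6-H, 5-OH is already fixed by the constitution of 14, and C5 is the only position open for closure. The electron-rich C5 (β-carbon of the ring enol ether) matches the electrophilic ketene carbon, and the new 5-OH is stabilised by a hydrogen bond to the C4 carbonyl.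

**Step 7**
Reactants: 17 3-(benzyloxy)-8-(butyryloxy)-5-hydroxy-7-methoxyflavone
Product: 18 8-(butyryloxy)-3,5-dihydroxy-7-methoxyflavone (target)
Conditions: H2 (1 atm), Pd/C (10 wt%), EtOAc, rt
Reagents that add atoms: none
Why: Catalytic hydrogenolysis of the benzylic C–O bond; the neutral aprotic medium should leave the aryl butyrate untouched and the flavone C2=C3 bond is not reduced under these conditions.

**Compound list**
1 | furfural | O=Cc1ccco1 | starting material
2 | phenylmagnesium bromide | Br[Mg]c1ccccc1 | starting material
3 | furan-2-yl(phenyl)methanol (racemic) | OC(c1ccco1)c1ccccc1 | intermediate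
4 | 6-hydroxy-2-phenyl-2H-pyran-3(6H)-one (racemic, mixture of diastereomers) | OC1C=CC(=O)C(c2ccccc2)O1 | intermediate
5 | 4-chloro-6-hydroxy-2-phenyl-2H-pyran-3(6H)-one (racemic, mixture of diastereomers) | OC1C=C(Cl)C(=O)C(c2ccccc2)O1 | intermediate
6 | 3-hydroxy-2-phenyl-4H-pyran-4-one | O=c1ccoc(-c2ccccc2)c1O | intermediate
7 | 3-(benzyloxy)-2-phenyl-4H-pyran-4-one | O=c1ccoc(-c2ccccc2)c1OCc1ccccc1 | intermediate
8 | dimethyl squarate | COC1=C(OC)C(=O)C1=O | starting material
9 | 4-hydroxy-2,3-dimethoxycyclobut-2-en-1-one (racemic) | COC1=C(OC)C(=O)C1O | intermediate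
10 | 3-methoxycyclobut-3-ene-1,2-dione (methyl semisquarate) | COC1=CC(=O)C1=O | intermediate
11 | butyric anhydride | CCCC(=O)OC(=O)CCC | starting material
12 | 6-lithio-3-(benzyloxy)-2-phenyl-4H-pyran-4-one | [Li]c1cc(=O)c(OCc2ccccc2)c(-c2ccccc2)o1 | intermediate
13 | lithium 1-[5-(benzyloxy)-4-oxo-6-phenyl-4H-pyran-2-yl]-2-methoxy-4-oxocyclobut-2-en-1-olate (racemic) | [Li]OC1(c2cc(=O)c(OCc3ccccc3)c(-c3ccccc3)o2)C(OC)=CC1=O | intermediate
14 | 1-[5-(benzyloxy)-4-oxo-6-phenyl-4H-pyran-2-yl]-2-methoxy-4-oxocyclobut-2-en-1-yl butanoate (racemic) | CCCC(=O)OC1(c2cc(=O)c(OCc3ccccc3)c(-c3ccccc3)o2)C(OC)=CC1=O | intermediate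
15 | (1Z)-1-[5-(benzyloxy)-4-oxo-6-phenyl-4H-pyran-2-yl]-2-methoxy-4-oxobuta-1,3-dien-1-yl butanoate (dienylketene) | O=C=C/C(OC)=C(/OC(=O)CCC)c1cc(=O)c(OCc2ccccc2)c(-c2ccccc2)o1 | intermediate
16 | 3-(benzyloxy)-7-methoxy-4,5-dioxo-2-phenyl-4a,5-dihydro-4H-chromen-8-yl butanoate (racemic at C4a) | CCCC(=O)OC1=C2OC(c3ccccc3)=C(OCc3ccccc3)C(=O)C2C(=O)C=C1OC | intermediate
17 | 3-(benzyloxy)-5-hydroxy-7-methoxy-4-oxo-2-phenyl-4H-chromen-8-yl butanoate | CCCC(=O)Oc1c(OC)cc(O)c2c(=O)c(OCc3ccccc3)c(-c3ccccc3)oc12 | intermediate
18 | 3,5-dihydroxy-7-methoxy-4-oxo-2-phenyl-4H-chromen-8-yl butanoate (no stereocenters) | CCCC(=O)Oc1c(OC)cc(O)c2c(=O)c(O)c(-c3ccccc3)oc12 | target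

**Totals**
Total step count: 7.
Longest linear sequence: 6 steps (steps 1, 2, 3, 5, 6, 7); step 4 is a one-step side branch.

**Steps most likely to fail**

Step 6. The acyloxy group may not enforce outward rotation strongly enough, or the dienylketene may be diverted (acyl transfer to the ketene, dimerisation, loss of butyric acid) before 6π closure. The fallback sets out from the lithium alkoxide 13, which is quenched with aqueous NH4Cl in place of 11 to give the free carbinol 4-hydroxy-3-methoxy-4-[5-(benzyloxy)-4-oxo-6-phenyl-4H-pyran-2-yl]cyclobut-2-en-1-one F1. Heating F1 in degassed p-xylene under argon is the classical 4-hydroxycyclobutenone to hydroquinone rearrangement, with the hydroxyl rotating outward, and should give 3-(benzyloxy)-5,8-dihydroxy-7-methoxyflavone F2. Without exposure to air, F2 is acylated with 11 (1.05 equiv) and pyridine in CH2Cl2 at 0 °C; the 5-OH is held in a hydrogen bond to the C4 carbonyl, so only the 8-OH should react. This comes back to the route at 17.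

Step 5. Deprotonation may be slow or incomplete, letting the lithiated pyranone add in conjugate fashion to pyranone not yet metalated, and the hindered alkoxide may be acylated sluggishly. The fallback sets out from 7: deprotonation with LiTMP in the presence of ZnCl2·TMEDA in THF (each lithio species is trapped at once as a stable arylzinc), then I2, should give 3-(benzyloxy)-6-iodo-2-phenyl-4H-pyran-4-one F3. Iodine–lithium exchange on the isolated iodide with t-BuLi (2 equiv) in THF/Et2O at −100 °C generates the organolithium at once, free of amine and of unmetalated pyranone. This comes back to the route at 12, which is treated with 10 and 11 as before.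

Step 2. Over-chlorination or acid-induced ring cleavage of the phenyl-substituted pyranone may occur during the second halogenation and the hot-acid stage, in place of clean aromatisation. The fallback sets out from 3: NBS, NaHCO3, THF/H2O at 0 °C gives 4, now isolated. Acetalisation (HC(OMe)3, cat. TsOH, MeOH) gives 6-methoxy-2-phenyl-2H-pyran-3(6H)-one F4. Nucleophilic epoxidation of the enone (H2O2, cat. NaOH, MeOH, 0 °C) gives 4,5-epoxy-6-methoxy-2-phenyltetrahydropyran-3-one F5. Aqueous H2SO4 at 90 °C opens the epoxide, eliminates methanol and enolises. This comes back to the route at 6.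

**Further compounds**
F1 | step 6 | 4-hydroxy-3-methoxy-4-[5-(benzyloxy)-4-oxo-6-phenyl-4H-pyran-2-yl]cyclobut-2-en-1-one (racemic) | OC1(c2cc(=O)c(OCc3ccccc3)c(-c3ccccc3)o2)C(OC)=CC1=O
F2 | step 6 | 3-(benzyloxy)-5,8-dihydroxy-7-methoxyflavone | COc1cc(O)c2c(=O)c(OCc3ccccc3)c(-c3ccccc3)oc2c1O
F3 | step 5 | 3-(benzyloxy)-6-iodo-2-phenyl-4H-pyran-4-one | Ic1cc(=O)c(OCc2ccccc2)c(-c2ccccc2)o1
F4 | step 2 | 6-methoxy-2-phenyl-2H-pyran-3(6H)-one (racemic, mixture of diastereomers) | COC1C=CC(=O)C(c2ccccc2)O1
F5 | step 2 | 4,5-epoxy-6-methoxy-2-phenyltetrahydropyran-3-one (racemic, mixture of diastereomers) | COC1OC(c2ccccc2)C(=O)C2OC12
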